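**Retrosynthetic overview**

1. Ring locants: C1 (C=O), C2 (C–OCH3), C3 (=CH), C4 (CH–OH), C5 (CH–farnesyl), C6 (CH–CH3). The only ring of the target is closed last through the C3–C4 bond, by intramolecular CrCl2/NiCl2 (Nozaki–Hiyama–Kishi) addition of a C3 alkenylchromium to a C4 aldehyde.
2. Enabling feature: C4–OH is the γ-hydroxyl of the C1 enone (C1=O, C2=C3, C4–OH). C3 is therefore vinylic and β to the C1 ketone, so it can be carried as the enol triflate of a C1/C3 1,3-dicarbonyl, cis to the C1 acyl group, while C4 is an aldehyde 1,4 to that ketone.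
3. The enol triflate comes from a methoxymethyl ketone (C1–C2) by formylation (C3) and O-triflation; the ketone comes from a γ-lactone (C1 carbonyl, C4–O) and CH3OCH2Li.
4. One auxiliary-set centre (C5, Evans alkylation of a succinate imide with farnesyl bromide) relays C6 (trans methylation on the temporary γ-lactone ring) and then C4 (key step).
5. Ring order: temporary γ-lactone ring formed in step 3 and opened in step 5; cyclohexenone ring formed in step 9.

Key step: step 9

Remark on the chemistry: the target is taken as the (4R,5R,6R) isomer (4-OH and 5-farnesyl cis, 5-farnesyl and 6-methyl trans); compounds 1, 2, 4 and all reagents named are assumed to be commercial, farnesyl bromide as the (2E,6E) isomer.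

**Route**

Step 1
Reactants: 1 methyl 4-chloro-4-oxobutanoate; 2 (4R)-4-benzyl-1,3-oxazolidin-2-one
Product: 3 methyl 4-[(4R)-4-benzyl-2-oxo-1,3-oxazolidin-3-yl]-4-oxobutanoate
Conditions: Et3N, 4-(dimethylamino)pyridine (cat.), CH2Cl2, 0 °C → rt
Reagents that add atoms: none
Why: N-acylation of the oxazolidinone by the acid chloride through the acylpyridinium ion should give the succinate imide and leave the methyl ester untouched.

Step 2
Reactants: 3 methyl 4-[(4R)-4-benzyl-2-oxo-1,3-oxazolidin-3-yl]-4-oxobutanoate; 4 (2E,6E)-1-bromo-3,7,11-trimethyldodeca-2,6,10-triene (farnesyl bromide)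
Product: 6 methyl (3R,5E,9E)-3-{[(4R)-4-benzyl-2-oxo-1,3-oxazolidin-3-yl]carbonyl}-6,10,14-trimethylpentadeca-5,9,13-trienoate, via sodium enolate 5 (not isolated)
Conditions: NaN(SiMe3)2, THF, −78 °C; then 4, −78 → −40 °C
Reagents that add atoms: none
Why: Evans alkylation: the chelated Z sodium enolate of the imide (far more acidic than the ester) should be alkylated by the primary allylic bromide (SN2, E geometry kept) on the face opposite the benzyl group, which sets C5 as R.

Step 3
Reactants: 6 methyl (3R,5E,9E)-3-{[(4R)-4-benzyl-2-oxo-1,3-oxazolidin-3-yl]carbonyl}-6,10,14-trimethylpentadeca-5,9,13-trienoate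
Product: 8 (4R)-4-[(2E,6E)-3,7,11-trimethyldodeca-2,6,10-trien-1-yl]oxolan-2-one, via hydroxy ester 7 (not isolated)
Conditions: NaBH4, THF/H2O (3:1), 0 °C → rt; then pyridinium p-toluenesulfonate (cat.), CH2Cl2, rt
Reagents that add atoms: none
Why: Borohydride reduction of the activated imide carbonyl should release the auxiliary and give the primary alcohol, which lactonizes onto the methyl ester (5-exo-trig); the ester, the alkenes and C5 are not affected.

Step 4
Reactants: 8 (4R)-4-[(2E,6E)-3,7,11-trimethyldodeca-2,6,10-trien-1-yl]oxolan-2-one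
Product: 10 (3R,4R)-3-methyl-4-[(2E,6E)-3,7,11-trimethyldodeca-2,6,10-trien-1-yl]oxolan-2-one, via lithium enolate 9 (not isolated)
Conditions: LiN(i-Pr)2, THF, −78 °C; then CH3I, −78 → −40 °C
Reagents that add atoms: iodomethane, CI
Why: Lactone enolate alkylation: iodomethane should enter anti to the adjacent farnesyl group of the planar five-ring enolate (1,2-induction), giving the trans lactone and so C6 as R.

Step 5
Reactants: 10 (3R,4R)-3-methyl-4-[(2E,6E)-3,7,11-trimethyldodeca-2,6,10-trien-1-yl]oxolan-2-one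
Product: 11 (3R,4R,6E,10E)-4-(hydroxymethyl)-1-methoxy-3,7,11,15-tetramethylhexadeca-6,10,14-trien-2-one
Conditions: Bu3SnCH2OCH3, n-BuLi, THF, −78 °C; then 10, −78 °C; H2O
Reagents that add atoms: tributyl(methoxymethyl)stannane, COC[Sn](CCCC)(CCCC)CCCC
Why: Tin–lithium exchange gives (methoxymethyl)lithium, whose addition to the lactone should stop at the lithium hemiketal at −78 °C and deliver the methoxymethyl ketone (C1–C2) and the free C4 alcohol on work-up (organolithium addition to a lactone).

Step 6
Reactants: 11 (3R,4R,6E,10E)-4-(hydroxymethyl)-1-methoxy-3,7,11,15-tetramethylhexadeca-6,10,14-trien-2-one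
Product: 12 (3R,4R,6E,10E)-1-methoxy-3,7,11,15-tetramethyl-4-{[(triethylsilyl)oxy]methyl}hexadeca-6,10,14-trien-2-one
Conditions: Et3SiCl, imidazole, CH2Cl2, 0 °C
Reagents that add atoms: chlorotriethylsilane, CC[Si](Cl)(CC)CC
Why: Silyl ether formation at the primary alcohol should trap the open hydroxy ketone form under neutral conditions that do not touch the ketone or its α-centre.

Step 7
Reactants: 12 (3R,4R,6E,10E)-1-methoxy-3,7,11,15-tetramethyl-4-{[(triethylsilyl)oxy]methyl}hexadeca-6,10,14-trien-2-one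
Product: 15 (1E,4R,5R,7E,11E)-2-methoxy-4,8,12,16-tetramethyl-3-oxo-5-{[(triethylsilyl)oxy]methyl}heptadeca-1,7,11,15-tetraen-1-yl trifluoromethanesulfonate, via lithium enolate 13 (not isolated), via lithium formyl enolate 14 (not isolated)
Conditions: LiN(i-Pr)2, THF, −78 °C; HCO2CH2CF3, −78 °C; then N-(5-chloropyridin-2-yl)bis(trifluoromethanesulfonyl)imide, −78 → 0 °C
Reagents that add atoms: 2,2,2-trifluoroethyl formate, O=COCC(F)(F)F; N-(5-chloropyridin-2-yl)-1,1,1-trifluoro-N-(trifluoromethylsulfonyl)methanesulfonamide, Clc1ccc(nc1)N(S(=O)(=O)C(F)(F)F)S(=O)(=O)C(F)(F)F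
Why: Kinetic deprotonation should occur at the CH2 between the carbonyl and the methoxy group (the C6 methine is hindered), Claisen formylation then gives the chelated enolate of the 3-oxo aldehyde (C3 added), and O-sulfonylation at the less hindered formyl oxygen of this U-shaped chelate should give the E enol triflate with the triflate cis to the C1 acyl group.

Step 8
Reactants: 15 (1E,4R,5R,7E,11E)-2-methoxy-4,8,12,16-tetramethyl-3-oxo-5-{[(triethylsilyl)oxy]methyl}heptadeca-1,7,11,15-tetraen-1-yl trifluoromethanesulfonate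
Product: 16 (1E,4R,5R,7E,11E)-5-formyl-2-methoxy-4,8,12,16-tetramethyl-3-oxoheptadeca-1,7,11,15-tetraen-1-yl trifluoromethanesulfonate
Conditions: (COCl)2, DMSO, CH2Cl2, −78 → −40 °C; then i-Pr2NEt, −78 → 0 °C
Reagents that add atoms: none
Why: Swern oxidation applied directly to a primary triethylsilyl ether (activated DMSO displaces the silyl group from oxygen and the alkoxysulfonium ylide collapses) should give the C4 aldehyde without a separate deprotection, and the low temperature and hindered amine protect the C5 centre.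

Step 9
Reactants: 16 (1E,4R,5R,7E,11E)-5-formyl-2-methoxy-4,8,12,16-tetramethyl-3-oxoheptadeca-1,7,11,15-tetraen-1-yl trifluoromethanesulfonate
Product: 17 (4R,5R,6R)-4-hydroxy-2-methoxy-6-methyl-5-[(2E,6E)-3,7,11-trimethyldodeca-2,6,10-trien-1-yl]cyclohex-2-en-1-one
Conditions: CrCl2 (excess), NiCl2 (cat.), degassed DMF, rt, high dilution; aqueous work-up
Reagents that add atoms: none
Why: Nozaki–Hiyama–Kishi reaction: zerovalent nickel (formed from NiCl2 by CrCl2) inserts into the C3–O bond of the enol triflate, transmetallation gives the C3 alkenylchromium with the double-bond geometry kept, and this adds to the C4 aldehyde; the closest known reaction type is the CrCl2/NiCl2 coupling of alkenyl triflates and β-halo enones with aldehydes. The cyclohexenone ring closes by a 6-exo-trig addition to the aldehyde carbonyl with the C2=C3 bond ending endocyclic, which requires the triflate to sit cis to the C1 acyl group. The new stereocentre C4 is controlled by C5: in the half-chair transition state the farnesyl (C5) and methyl (C6) groups are pseudoequatorial, the farnesyl CH2 lies anti to the incoming C3 (Felkin–Anh), and the aldehyde oxygen, bound to the chromium on C3 in a four-centre arrangement, is held roughly perpendicular to the enone plane (pseudoaxial), so the hydroxyl should end cis to the farnesyl group (4R). The step needs chemoselectivity for the aldehyde over the C1 ketone, which alkenylchromium reagents normally show. The neutral medium should avoid Paal–Knorr furan formation and epimerization at C5 and C6 of the 1,4-keto aldehyde, and high dilution suppresses intermolecular coupling. The enol ether and the three trisubstituted alkenes are inert to divalent chromium.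

**Compound list**

1 | methyl 4-chloro-4-oxobutanoate | COC(=O)CCC(=O)Cl | starting material
2 | (4R)-4-benzyl-1,3-oxazolidin-2-one | O=C1N[C@H](Cc2ccccc2)CO1 | starting material
3 | methyl 4-[(4R)-4-benzyl-2-oxo-1,3-oxazolidin-3-yl]-4-oxobutanoate | COC(=O)CCC(=O)N1[C@H](Cc2ccccc2)COC1=O | intermediate
4 | (2E,6E)-1-bromo-3,7,11-trimethyldodeca-2,6,10-triene | BrC/C=C(\C)CC/C=C(\C)CCC=C(C)C | starting material
5 | sodium Z-enolate of 3 | [Na+].COC(=O)C/C=C(\[O-])N1[C@H](Cc2ccccc2)COC1=O | intermediate
6 | methyl (3R,5E,9E)-3-{[(4R)-4-benzyl-2-oxo-1,3-oxazolidin-3-yl]carbonyl}-6,10,14-trimethylpentadeca-5,9,13-trienoate | COC(=O)C[C@@H](C/C=C(\C)CC/C=C(\C)CCC=C(C)C)C(=O)N1[C@H](Cc2ccccc2)COC1=O | intermediate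
7 | methyl (3R,5E,9E)-3-(hydroxymethyl)-6,10,14-trimethylpentadeca-5,9,13-trienoate | COC(=O)C[C@H](CO)C/C=C(\C)CC/C=C(\C)CCC=C(C)C | intermediate
8 | (4R)-4-[(2E,6E)-3,7,11-trimethyldodeca-2,6,10-trien-1-yl]oxolan-2-one | O=C1C[C@@H](C/C=C(\C)CC/C=C(\C)CCC=C(C)C)CO1 | intermediate
9 | lithium enolate of 8 | [Li+].[O-]C1=C[C@@H](C/C=C(\C)CC/C=C(\C)CCC=C(C)C)CO1 | intermediate
10 | (3R,4R)-3-methyl-4-[(2E,6E)-3,7,11-trimethyldodeca-2,6,10-trien-1-yl]oxolan-2-one | O=C1OC[C@H](C/C=C(\C)CC/C=C(\C)CCC=C(C)C)[C@H]1C | intermediate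
11 | (3R,4R,6E,10E)-4-(hydroxymethyl)-1-methoxy-3,7,11,15-tetramethylhexadeca-6,10,14-trien-2-one | COCC(=O)[C@H](C)[C@H](CO)C/C=C(\C)CC/C=C(\C)CCC=C(C)C | intermediate
12 | (3R,4R,6E,10E)-1-methoxy-3,7,11,15-tetramethyl-4-{[(triethylsilyl)oxy]methyl}hexadeca-6,10,14-trien-2-one | COCC(=O)[C@H](C)[C@H](CO[Si](CC)(CC)CC)C/C=C(\C)CC/C=C(\C)CCC=C(C)C | intermediate
13 | lithium Z-enolate of 12 (C1=C2 of the chain) | [Li+].CO/C=C(\[O-])[C@H](C)[C@H](CO[Si](CC)(CC)CC)C/C=C(\C)CC/C=C(\C)CCC=C(C)C | intermediate
14 | lithium enolate of the 1-formyl derivative of 12 (oxygen cis to the acyl group) | [Li+].[O-]/C=C(OC)\C(=O)[C@H](C)[C@H](CO[Si](CC)(CC)CC)C/C=C(\C)CC/C=C(\C)CCC=C(C)C | intermediate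
15 | (1E,4R,5R,7E,11E)-2-methoxy-4,8,12,16-tetramethyl-3-oxo-5-{[(triethylsilyl)oxy]methyl}heptadeca-1,7,11,15-tetraen-1-yl trifluoromethanesulfonate | O=S(=O)(O/C=C(OC)\C(=O)[C@H](C)[C@H](CO[Si](CC)(CC)CC)C/C=C(\C)CC/C=C(\C)CCC=C(C)C)C(F)(F)F | intermediate
16 | (1E,4R,5R,7E,11E)-5-formyl-2-methoxy-4,8,12,16-tetramethyl-3-oxoheptadeca-1,7,11,15-tetraen-1-yl trifluoromethanesulfonate | O=S(=O)(O/C=C(OC)\C(=O)[C@H](C)[C@H](C=O)C/C=C(\C)CC/C=C(\C)CCC=C(C)C)C(F)(F)F | intermediate
17 | (4R,5R,6R)-4-hydroxy-2-methoxy-6-methyl-5-[(2E,6E)-3,7,11-trimethyldodeca-2,6,10-trien-1-yl]cyclohex-2-en-1-one | COC1=C[C@H](O)[C@H](C/C=C(\C)CC/C=C(\C)CCC=C(C)C)[C@@H](C)C1=O | target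

**Step count and risks**

Total step count: 9. Longest linear sequence: 9 steps (1 to 17).

Steps most likely to fail:

Step 9. What may go wrong: poor facial selectivity in the addition to the aldehyde (attack on the other carbonyl face, giving the 4S epimer), or loss of the alkenylchromium by protonation before it adds. Fallback: setting out from 16, the same CrCl2/NiCl2 closure is accepted with the wrong face and gives the (4S,5R,6R)-4-epi alcohol F1. A Mitsunobu reaction (4-nitrobenzoic acid, PPh3, diisopropyl azodicarboxylate, THF, 0 °C) should invert C4 by SN2 and give the (4R) 4-nitrobenzoate F2. Methanolysis (K2CO3, MeOH, 0 °C) removes the ester and comes back to the route at 17.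

Step 7. What may go wrong: deprotonation at the wrong α-carbon with epimerization at C6, or sulfonylation at the ketone oxygen instead of the formyl oxygen. Fallback: setting out from 12, heating with tert-butoxybis(dimethylamino)methane (toluene, 60 °C), which can condense only at the CH2 next to the methoxy group, should give the enaminone F3. Cold aqueous NaOH/THF followed by a pH 6 buffer hydrolyses it to the hydroxymethylene ketone F4. Triflation with (CF3SO2)2O and i-Pr2NEt in CH2Cl2 at −78 °C comes back to the route at 15.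

Step 8. What may go wrong: displacement of the triflate by chloride or amine through addition–elimination at the β-carbon of the enone, incomplete activation of the silyl ether, or epimerization at C5 on warming. Fallback: setting out from 15, HF·pyridine in THF/pyridine at 0 °C removes the silyl group to give the primary alcohol F5. Dess–Martin oxidation (NaHCO3, CH2Cl2, 0 °C) then comes back to the route at 16.

**Further compounds**

F1 | step 9 | (4S,5R,6R)-4-hydroxy-2-methoxy-6-methyl-5-[(2E,6E)-3,7,11-trimethyldodeca-2,6,10-trien-1-yl]cyclohex-2-en-1-one | COC1=C[C@@H](O)[C@H](C/C=C(\C)CC/C=C(\C)CCC=C(C)C)[C@@H](C)C1=O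
F2 | step 9 | (1R,5R,6R)-3-methoxy-5-methyl-4-oxo-6-[(2E,6E)-3,7,11-trimethyldodeca-2,6,10-trien-1-yl]cyclohex-2-en-1-yl 4-nitrobenzoate | COC1=C[C@H](OC(=O)c2ccc(cc2)[N+](=O)[O-])[C@H](C/C=C(\C)CC/C=C(\C)CCC=C(C)C)[C@@H](C)C1=O
F3 | step 7 | (4R,5R,7E,11E)-1-(dimethylamino)-2-methoxy-4,8,12,16-tetramethyl-5-{[(triethylsilyl)oxy]methyl}heptadeca-1,7,11,15-tetraen-3-one (C1=C2 geometry not defined) | CN(C)C=C(OC)C(=O)[C@H](C)[C@H](CO[Si](CC)(CC)CC)C/C=C(\C)CC/C=C(\C)CCC=C(C)C
F4 | step 7 | (1E,4R,5R,7E,11E)-1-hydroxy-2-methoxy-4,8,12,16-tetramethyl-5-{[(triethylsilyl)oxy]methyl}heptadeca-1,7,11,15-tetraen-3-one | O/C=C(OC)\C(=O)[C@H](C)[C@H](CO[Si](CC)(CC)CC)C/C=C(\C)CC/C=C(\C)CCC=C(C)C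
F5 | step 8 | (1E,4R,5R,7E,11E)-5-(hydroxymethyl)-2-methoxy-4,8,12,16-tetramethyl-3-oxoheptadeca-1,7,11,15-tetraen-1-yl trifluoromethanesulfonate | O=S(=O)(O/C=C(OC)\C(=O)[C@H](C)[C@H](CO)C/C=C(\C)CC/C=C(\C)CCC=C(C)C)C(F)(F)F
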